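**Retrosynthetic overview**
1. Calycopterin ⇐ chelation-directed 5-O-demethylation and 4'-O-debenzylation of 4'-benzyloxy-3,5,6,7,8-pentamethoxyflavone.
2. The 3-OMe group ⇐ O-methylation of the flavonol ⇐ C-3 hydroxylation (epoxidation and ring opening) of the 3-unsubstituted flavone.
3. Ring C (the pyranone) is the only ring built and it closes last ⇐ oxidative oxa-Michael cyclisation of a 2'-hydroxychalcone.
4. Key C–C bond (future C2–C3) ⇐ intermolecular Claisen–Schmidt aldol condensation of the ring A acetophenone with 4-(benzyloxy)benzaldehyde (ring B).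
5. Ring A acetophenone ⇐ ortho-acylation of 2,3,4,5-tetramethoxyphenol ⇐ 2,3,4-trimethoxybenzaldehyde by two CHO-to-OH exchanges. Rings A and B are bought as arenes.

Assumption: calycopterin has no stereocentre, stereogenic axis or configured double bond. It is achiral, so the compound drawn is the only form and no asymmetric step is needed.

**Step 1**
Reactants: 1 2,3,4-trimethoxybenzaldehyde
Product: 3 2,3,4-trimethoxyphenol, via 2,3,4-trimethoxyphenyl formate 2 (not isolated)
Conditions: mCPBA (1.3 equiv), CH2Cl2, 0 °C to rt; aq NaHCO3 wash; then K2CO3 (0.2 equiv), MeOH, rt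
Reagents that add atoms: mCPBA, O=C(OO)c1cccc(Cl)c1
Why: In this Baeyer–Villiger (Dakin-type) oxidation the electron-rich aryl group migrates in the Criegee adduct to give formate 2, whose base-catalysed methanolysis frees the phenol, and no stereocentre is formed.

**Step 2**
Reactants: 3 2,3,4-trimethoxyphenol
Product: 4 1,2,3,4-tetramethoxybenzene
Conditions: MeI (1.5 equiv), K2CO3 (2 equiv), acetone, reflux
Reagents that add atoms: iodomethane, CI
Why: This is a Williamson O-methylation (SN2) of the potassium phenolate, the only nucleophilic site present, and no stereocentre is formed.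

**Step 3**
Reactants: 4 1,2,3,4-tetramethoxybenzene
Product: 7 2,3,4,5-tetramethoxybenzaldehyde, via aryllithium 5 (not isolated), via lithium hemiaminal alkoxide 6 (not isolated)
Conditions: n-BuLi (1.2 equiv), TMEDA (1.2 equiv), THF, 0 °C; DMF (2 equiv), −78 °C to rt; 1 M HCl
Reagents that add atoms: N,N-dimethylformamide, CN(C)C=O
Why: Directed ortho-metalation next to a methoxy group can give only one aryllithium because the two free positions of symmetrical 4 are equivalent, and Bouveault-type formylation with DMF follows, the racemic hemiaminal carbon of 6 vanishing on hydrolysis.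

**Step 4**
Reactants: 7 2,3,4,5-tetramethoxybenzaldehyde
Product: 9 2,3,4,5-tetramethoxyphenol, via 2,3,4,5-tetramethoxyphenyl formate 8 (not isolated)
Conditions: mCPBA (1.3 equiv), CH2Cl2, 0 °C to rt; aq NaHCO3 wash; then K2CO3 (0.2 equiv), MeOH, rt, under N2
Reagents that add atoms: mCPBA, O=C(OO)c1cccc(Cl)c1
Why: A second Baeyer–Villiger oxidation with migration of the very electron-rich aryl group and methanolysis of formate 8 installs the fifth ring oxygen exactly where the formyl carbon stood, and no stereocentre is formed.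

**Step 5**
Reactants: 9 2,3,4,5-tetramethoxyphenol
Product: 12 1-(2-hydroxy-3,4,5,6-tetramethoxyphenyl)ethanone, via aryl acetate 10 (not isolated), via difluoroboron chelate 11 (not isolated)
Conditions: Ac2O (1.5 equiv), BF3·OEt2 (4 equiv), 70 °C, 2 h; then aq EtOH, reflux
Reagents that add atoms: acetic anhydride, CC(=O)OC(C)=O
Why: O-acetylation followed by BF3-promoted Fries rearrangement (Friedel–Crafts acylation) can reach only the single free ring position, ortho to the phenol, and the ketone is held as BF2 chelate 11 until hydrolysis, with no stereocentre formed.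

**Step 6 (key C–C bond formation)**
Reactants: 12 1-(2-hydroxy-3,4,5,6-tetramethoxyphenyl)ethanone; 13 4-(benzyloxy)benzaldehyde
Product: 15 (E)-3-[4-(benzyloxy)phenyl]-1-(2-hydroxy-3,4,5,6-tetramethoxyphenyl)prop-2-en-1-one, via aldol adduct 14 (not isolated)
Conditions: KOH (50% aq, 10 equiv), EtOH, rt, 24–48 h; 2 M HCl, 0 °C
Reagents that add atoms: none
Why: In this Claisen–Schmidt crossed aldol condensation 12 is the only enolisable partner and 13 the only good electrophile, and E1cB dehydration of racemic aldol 14 erases its carbinol stereocentre and gives the thermodynamically favoured E-enone.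

**Step 7**
Reactants: 15 (E)-3-[4-(benzyloxy)phenyl]-1-(2-hydroxy-3,4,5,6-tetramethoxyphenyl)prop-2-en-1-one
Product: 17 2-[4-(benzyloxy)phenyl]-5,6,7,8-tetramethoxy-4H-chromen-4-one (4'-benzyloxy-5,6,7,8-tetramethoxyflavone), via flavanone 16 (not isolated)
Conditions: I2 (0.1 equiv), DMSO, 130 °C, 2–3 h; aq Na2S2O3 work-up
Reagents that add atoms: none
Why: In this iodine-catalysed oxidative cyclisation a 6-endo oxa-Michael closure of ring C gives racemic flavanone 16, then α-iodination and loss of HI aromatise the pyranone and erase the C-2 stereocentre while DMSO reoxidises HI to I2, which avoids the aurone problem of alkaline peroxide with 6'-methoxychalcones.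

**Step 8**
Reactants: 17 4'-benzyloxy-5,6,7,8-tetramethoxyflavone
Product: 19 2-[4-(benzyloxy)phenyl]-3-hydroxy-5,6,7,8-tetramethoxy-4H-chromen-4-one, via flavone 2,3-epoxide 18 (not isolated)
Conditions: DMDO (about 0.07 M in acetone, 3 equiv), CH2Cl2, 0 °C to rt; then p-TsOH·H2O (0.1 equiv), CH2Cl2, rt
Reagents that add atoms: dimethyldioxirane, CC1(C)OO1
Why: Electrophilic epoxidation of the enol-ether-like C2–C3 bond is followed by acid-catalysed epoxide opening through the aryl-stabilised C-2 oxocarbenium ion and loss of H-3, which gives the flavonol and removes both stereocentres of racemic 18.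

**Step 9**
Reactants: 19 4'-benzyloxy-3-hydroxy-5,6,7,8-tetramethoxyflavone
Product: 20 2-[4-(benzyloxy)phenyl]-3,5,6,7,8-pentamethoxy-4H-chromen-4-one
Conditions: MeI (2 equiv), K2CO3 (3 equiv), acetone, reflux
Reagents that add atoms: iodomethane, CI
Why: This is a Williamson O-methylation of the acidic 3-hydroxyl, the only free OH in the molecule, and no stereocentre is formed.

**Step 10**
Reactants: 20 4'-benzyloxy-3,5,6,7,8-pentamethoxyflavone
Product: 21 2-(4-hydroxyphenyl)-3,5,6,7,8-pentamethoxy-4H-chromen-4-one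
Conditions: H2 (1 atm), 10% Pd/C, EtOAc–MeOH (1:1), rt
Reagents that add atoms: none
Why: Catalytic hydrogenolysis cleaves the benzylic C–O bond, while the tetrasubstituted vinylogous-ester C2–C3 bond and the aryl methyl ethers are inert at 1 atm and rt, and removing the benzyl group first keeps it out of the Lewis-acid step.

**Step 11**
Reactants: 21 4'-hydroxy-3,5,6,7,8-pentamethoxyflavone
Product: 23 calycopterin (5-hydroxy-2-(4-hydroxyphenyl)-3,6,7,8-tetramethoxy-4H-chromen-4-one), via aluminium phenolate chelate 22 (not isolated)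
Conditions: AlCl3 (5 equiv), MeCN, 60 °C, 1–2 h (TLC control); then 2 M HCl, 60 °C, 20 min
Reagents that add atoms: none
Why: In this chelation-directed Lewis-acid ether cleavage AlCl3 bridges the C-4 carbonyl and the peri 5-methoxy oxygen in a six-membered chelate, so chloride removes only that methyl group by SN2, while the 3-methoxy group (only a five-membered chelate possible) and the 6-, 7- and 8-methoxy groups survive these mild conditions.

**Compound list**
1 | 2,3,4-trimethoxybenzaldehyde | COc1ccc(C=O)c(OC)c1OC | starting material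
2 | 2,3,4-trimethoxyphenyl formate | COc1ccc(OC=O)c(OC)c1OC | intermediate
3 | 2,3,4-trimethoxyphenol | COc1ccc(O)c(OC)c1OC | intermediate
4 | 1,2,3,4-tetramethoxybenzene | COc1ccc(OC)c(OC)c1OC | intermediate
5 | (2,3,4,5-tetramethoxyphenyl)lithium | [Li]c1cc(OC)c(OC)c(OC)c1OC | intermediate
6 | lithium (dimethylamino)(2,3,4,5-tetramethoxyphenyl)methanolate (racemic) | [Li]OC(N(C)C)c1cc(OC)c(OC)c(OC)c1OC | intermediate
7 | 2,3,4,5-tetramethoxybenzaldehyde | O=Cc1cc(OC)c(OC)c(OC)c1OC | intermediate
8 | 2,3,4,5-tetramethoxyphenyl formate | O=COc1cc(OC)c(OC)c(OC)c1OC | intermediate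
9 | 2,3,4,5-tetramethoxyphenol | Oc1cc(OC)c(OC)c(OC)c1OC | intermediate
10 | 2,3,4,5-tetramethoxyphenyl acetate | CC(=O)Oc1cc(OC)c(OC)c(OC)c1OC | intermediate
11 | difluoroboron O,O-chelate of 12 | CC1=[O+][B-](F)(F)Oc2c(OC)c(OC)c(OC)c(OC)c12 | intermediate
12 | 1-(2-hydroxy-3,4,5,6-tetramethoxyphenyl)ethanone | CC(=O)c1c(O)c(OC)c(OC)c(OC)c1OC | intermediate
13 | 4-(benzyloxy)benzaldehyde | O=Cc1ccc(OCc2ccccc2)cc1 | starting material
14 | 3-[4-(benzyloxy)phenyl]-3-hydroxy-1-(2-hydroxy-3,4,5,6-tetramethoxyphenyl)propan-1-one (racemic) | O=C(CC(O)c1ccc(OCc2ccccc2)cc1)c1c(O)c(OC)c(OC)c(OC)c1OC | intermediate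
15 | (E)-3-[4-(benzyloxy)phenyl]-1-(2-hydroxy-3,4,5,6-tetramethoxyphenyl)prop-2-en-1-one | O=C(/C=C/c1ccc(OCc2ccccc2)cc1)c1c(O)c(OC)c(OC)c(OC)c1OC | intermediate
16 | 2-[4-(benzyloxy)phenyl]-5,6,7,8-tetramethoxychroman-4-one (racemic) | O=C1CC(c2ccc(OCc3ccccc3)cc2)Oc2c1c(OC)c(OC)c(OC)c2OC | intermediate
17 | 4'-benzyloxy-5,6,7,8-tetramethoxyflavone | COc1c(OC)c(OC)c2c(=O)cc(-c3ccc(OCc4ccccc4)cc3)oc2c1OC | intermediate
18 | 4'-benzyloxy-2,3-epoxy-5,6,7,8-tetramethoxyflavanone (racemic, cis-fused) | O=C1C2OC2(c2ccc(OCc3ccccc3)cc2)Oc2c1c(OC)c(OC)c(OC)c2OC | intermediate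
19 | 4'-benzyloxy-3-hydroxy-5,6,7,8-tetramethoxyflavone | COc1c(OC)c(OC)c2c(=O)c(O)c(-c3ccc(OCc4ccccc4)cc3)oc2c1OC | intermediate
20 | 4'-benzyloxy-3,5,6,7,8-pentamethoxyflavone | COc1c(OC)c(OC)c2c(=O)c(OC)c(-c3ccc(OCc4ccccc4)cc3)oc2c1OC | intermediate
21 | 4'-hydroxy-3,5,6,7,8-pentamethoxyflavone | COc1c(OC)c(OC)c2c(=O)c(OC)c(-c3ccc(O)cc3)oc2c1OC | intermediate
22 | 5,4'-bis(dichloroaluminium) phenolate of 23 (5-O–Al chelated to the C-4 carbonyl) | COc1c(OC)c(O[Al](Cl)Cl)c2c(=O)c(OC)c(-c3ccc(O[Al](Cl)Cl)cc3)oc2c1OC | intermediate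
23 | calycopterin, 5,4'-dihydroxy-3,6,7,8-tetramethoxyflavone (achiral) | COc1c(OC)c(O)c2c(=O)c(OC)c(-c3ccc(O)cc3)oc2c1OC | target

**Total step count:** 11.
**Longest linear sequence:** 11 steps (1 to 23). Compound 13 is bought and enters at step 6.

**Three steps most likely to fail**

Risk at step 8 (C-3 hydroxylation). The C2–C3 bond is a deactivated vinylogous ester, so excess DMDO and long times are needed, and flavonol 19 or electron-rich ring A may over-oxidise. The fallback sets out from 17 and comes back at 19, and it replaces electrophilic oxidation by deprotonation, borylation and oxidation. Compound 17 is deprotonated at C-3 with LiN(iPr)2 (THF, −78 °C) to 4'-benzyloxy-3-lithio-5,6,7,8-tetramethoxyflavone F4. This is trapped with B(OMe)3 and acidified with AcOH to give dimethyl (4'-benzyloxy-5,6,7,8-tetramethoxyflavon-3-yl)boronate F5. Oxidation in the same flask with 30% H2O2 gives 19.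

Risk at step 11 (selective 5-O-demethylation). Overexposure can also remove the 3- or 6-methyl group. The fallback sets out from 17 and comes back at 23. It moves the differentiation of O-5 to the flavone stage, where no 3-methoxy group competes.
- BCl3 (3 equiv, CH2Cl2, −78 to 0 °C) cleaves the chelated 5-OMe and the benzyl ether of 17 to give 5,4'-dihydroxy-6,7,8-trimethoxyflavone F6.
- BnBr and K2CO3 in DMF at 70 °C give 5,4'-bis(benzyloxy)-6,7,8-trimethoxyflavone F7.
- DMDO gives 5,4'-bis(benzyloxy)-2,3-epoxy-6,7,8-trimethoxyflavanone F8.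
- Catalytic p-TsOH opens this to 5,4'-bis(benzyloxy)-3-hydroxy-6,7,8-trimethoxyflavone F9.
- MeI and K2CO3 give 5,4'-bis(benzyloxy)-3,6,7,8-tetramethoxyflavone F10.
- Hydrogenolysis (H2, 10% Pd/C) removes both benzyl groups and gives 23 directly.

Risk at step 5 (acylation). The site is crowded, phenol 9 is oxidation-sensitive, and BF3 may strip the methoxy group ortho to the new ketone. The fallback sets out from 9 and comes back at 12, and it replaces the electrophilic acylation by an anionic one. Compound 9 is methylated (MeI, K2CO3, acetone) to pentamethoxybenzene F1. This is deprotonated at its only ring C–H (n-BuLi, TMEDA, THF, 0 °C) to (pentamethoxyphenyl)lithium F2. Acylation with N-methoxy-N-methylacetamide and a 1 M HCl quench give 1-(2,3,4,5,6-pentamethoxyphenyl)ethanone F3. BCl3 (1.1 equiv, CH2Cl2, −78 to 0 °C) then removes one of the two equivalent methoxy groups ortho to the carbonyl and gives 12.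

**Further compounds**
F1 | step 5 | pentamethoxybenzene | COc1cc(OC)c(OC)c(OC)c1OC
F2 | step 5 | (pentamethoxyphenyl)lithium | [Li]c1c(OC)c(OC)c(OC)c(OC)c1OC
F3 | step 5 | 1-(2,3,4,5,6-pentamethoxyphenyl)ethanone | CC(=O)c1c(OC)c(OC)c(OC)c(OC)c1OC
F4 | step 8 | 4'-benzyloxy-3-lithio-5,6,7,8-tetramethoxyflavone | COc1c(OC)c(OC)c2c(=O)c([Li])c(-c3ccc(OCc4ccccc4)cc3)oc2c1OC
F5 | step 8 | dimethyl (4'-benzyloxy-5,6,7,8-tetramethoxyflavon-3-yl)boronate | COB(OC)c1c(-c2ccc(OCc3ccccc3)cc2)oc2c(OC)c(OC)c(OC)c(OC)c2c1=O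
F6 | step 11 | 5,4'-dihydroxy-6,7,8-trimethoxyflavone | COc1c(OC)c(O)c2c(=O)cc(-c3ccc(O)cc3)oc2c1OC
F7 | step 11 | 5,4'-bis(benzyloxy)-6,7,8-trimethoxyflavone | COc1c(OC)c(OCc2ccccc2)c2c(=O)cc(-c3ccc(OCc4ccccc4)cc3)oc2c1OC
F8 | step 11 | 5,4'-bis(benzyloxy)-2,3-epoxy-6,7,8-trimethoxyflavanone (racemic) | O=C1C2OC2(c2ccc(OCc3ccccc3)cc2)Oc2c1c(OCc1ccccc1)c(OC)c(OC)c2OC
F9 | step 11 | 5,4'-bis(benzyloxy)-3-hydroxy-6,7,8-trimethoxyflavone | COc1c(OC)c(OCc2ccccc2)c2c(=O)c(O)c(-c3ccc(OCc4ccccc4)cc3)oc2c1OC
F10 | step 11 | 5,4'-bis(benzyloxy)-3,6,7,8-tetramethoxyflavone | COc1c(OC)c(OCc2ccccc2)c2c(=O)c(OC)c(-c3ccc(OCc4ccccc4)cc3)oc2c1OC
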